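In a closed flask the charged monomer is conserved: free monomer, monomer in chains and whatever has left by a side path always sum to the charge.

| setting | east | north | autumn | spring | midnight |
|---|---|---|---|---|---|
| free monomer | 0.078 M | 0.078 M | 0.078 M | 0.078 M | 0.078 M |
| initiator | 0.39 mM | 0.58 mM | 0.78 mM | 0.78 mM | 0.78 mM |
| temperature | 85 °C | 110 °C | 90 °C | 130 °C | 110 °C |
| remark | run made earlier | run made earlier |  |  |  |
| time |  |  | 25 h | 25 h | 25 h |

| run | time / h | monomer in chains / % | free monomer / % |
|---|---|---|---|
| east | 1.50 | 21.3 | 75.3 |
| east | 4.00 | 66.5 | 26.7 |
| east | 8.00 | 91.1 | 2.4 |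
| east | 20.0 | 91.5 | 0 |
| north | 1.00 | 75.7 | 10.2 |
| north | 3.00 | 85.5 | 0 |
| north | 4.00 | 83.1 | 0 |
| north | 8.00 | 86.0 | 1.5 |

(each reading ± 1 percentage point)



- the best flask by amount of monomer in chains, in percent of the free monomer charged; "all alike" if 1.5 percentage points covers them all (autumn / spring / midnight / all alike)
- amount of monomer in chains at the end, in percent of the free monomer charged, autumn
- amount of monomer in chains at the end, in percent of the free monomer charged, spring
- amount of monomer in chains at the end, in percent of the free monomer charged, midnight

Free monomer stood at 0% in the east run at 20.0 h and at 0% in the north run at 3.00 h, so we expect the 25 h flasks to finish and ask how the charge divides. Let ρ be the monomer lost per monomer in chains once free monomer has gone. East's last reading gives 0.0929, the loss ratio, a selectivity factor. North's last three readings average 84.9%, so ρ there reads 0.178. The share in chains is then 1/(1+ρ).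

Temperature and initiator changed together between these runs, so we reckon both ends. If initiator does nothing, ln ρ climbs 0.0261 K⁻¹, and autumn gets 90.4%. If ρ falls inversely with initiator, the climb is 0.0420 K⁻¹, and autumn gets 94.6%. Midnight lies between 84.9% and 88.3%. For spring, hotter than either run, the ends nearly join at 76.9% and 76.5%. We would commit to autumn as best.

The forecast also names autumn, with 88%, 84% and 78% for autumn, midnight and spring, reasoning that “a side path takes a fixed share of the monomer”. Its autumn figure lies below our lower end.

The flasks give 94.2% in autumn and 86.2% at midnight, both inside our brackets, so autumn is best. Spring gives 71.8%, below both our ends.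

    living end + monomer in chains → dead end (k = 0.0374 L mol⁻¹ min⁻¹, Ea = 82.0 kJ mol⁻¹)
    free monomer + initiator → living end + monomer in chains (k = 0.336 L mol⁻¹ min⁻¹, Ea = 85.0 kJ mol⁻¹)
    free monomer + living end → monomer in chains + living end, rate k3*[living end]*[free monomer] (k = 152 L mol⁻¹ min⁻¹, Ea = 59.0 kJ mol⁻¹)
    free monomer → uncatalysed product (k = 0.00501 min⁻¹, Ea = 124 kJ mol⁻¹)
    (constants at 110 °C)

The loss is mainly the step from free monomer to uncatalysed product: without it, spring reaches 99.4% in chains. Its activation energy of 124 kJ mol⁻¹ exceeds the 59.0 kJ mol⁻¹ of chain growth, and this is part of why ρ stands at 0.393 in spring, against 0.0617 in autumn and the 0.0929 read in the east run. The neighbour flask, autumn with free monomer cut to 0.019 M, has ρ = 0.117 and ends with 89.5% in chains.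

(The readings stem from a simulated flask for substances that don't exist; the scatter is artificial.)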